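The plan cuts the C3–C4 bond of the oxolane ring (lignan C8′–C8) by polarity reversal. A terminal epoxide is opened by titanocene(III) to a nucleophilic C8′ radical, which closes 5-exo-dig onto an aryl alkyne. This one operation forms the ring and the 8–8′ bond, funnels both epoxide epimers into one product, sets C3 trans to the C2 catechol ring, frees the C9′ hydroxyl and leaves an E-benzylidene group at C4. It exploits the contiguous C2–C3–C4–C7 array: the alkene geometry stores C7, and one syn hydroboration then writes C4 and C7 together. The precursor is an acyclic benzylic propargyl ether with a single defined stereocentre.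

Key step: step 6

Locants used: oxolane O1, C2 (= lignan C7′, bears the catechol ring), C3 (= C8′, bears C9′H2OH), C4 (= C8), C5 (= C9). C7 is the exocyclic carbinol carbon that bears the guaiacyl ring.
Assumption: compounds 1, 2, 5 and 8 are taken as commercially available.

Step 1
Reactants: 1 3,4-bis(benzyloxy)benzaldehyde; 2 vinylmagnesium bromide
Product: 3 (±)-1-[3,4-bis(benzyloxy)phenyl]prop-2-en-1-ol
Conditions: 2 (1.2 equiv), THF, −78 → 0 °C; aq NH4Cl
Reagents that add atoms: none
Why: Grignard 1,2-addition to an aromatic aldehyde brings in C8′ and C9′; the carbinol centre (future C2) forms racemic and is resolved in step 2.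

Step 2
Reactants: 3 (±)-1-[3,4-bis(benzyloxy)phenyl]prop-2-en-1-ol
Product: 4 (1S)-1-[3,4-bis(benzyloxy)phenyl]prop-2-en-1-ol
Conditions: immobilised Candida antarctica lipase B, vinyl acetate (0.6 equiv), MTBE, 30 °C, stopped just past half conversion; chromatography
Reagents that add atoms: none
Why: In this lipase-catalysed kinetic resolution by transesterification the Kazlauskas rule (aryl = large, vinyl = medium group) predicts acylation of the R alcohol, so the S alcohol, which carries the C2 configuration of the target, should stay unreacted and be separable from the acetate.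

Step 3
Reactants: 4 (1S)-1-[3,4-bis(benzyloxy)phenyl]prop-2-en-1-ol; 5 propargyl bromide
Product: 6 1,2-bis(benzyloxy)-4-[(1S)-1-(prop-2-yn-1-yloxy)prop-2-en-1-yl]benzene
Conditions: NaH, Bu4NI (cat.), THF, 0 °C → rt
Reagents that add atoms: none
Why: Williamson ether synthesis on a reactive propargylic bromide; the carbinol C–O bond is not broken, so the stereocentre is retained.

Step 4
Reactants: 6 1,2-bis(benzyloxy)-4-[(1S)-1-(prop-2-yn-1-yloxy)prop-2-en-1-yl]benzene
Product: 7 2-{(R)-[3,4-bis(benzyloxy)phenyl](prop-2-yn-1-yloxy)methyl}oxirane, both epimers at the oxirane CH (benzylic centre spatially unchanged, descriptor changed by CIP rank only)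
Conditions: mCPBA, CH2Cl2/aq NaHCO3, 0 °C → rt
Reagents that add atoms: mCPBA (3-chloroperoxybenzoic acid), OOC(=O)c1cccc(Cl)c1
Why: Prilezhaev epoxidation of the only alkene (terminal alkyne and arenes are much less nucleophilic, the buffer protects the acid-labile ether); no facial control is needed because the new centre becomes a planar radical in step 6.

Step 5
Reactants: 7 the epoxy propargyl ether (both epimers); 8 1-(benzyloxy)-4-bromo-2-methoxybenzene
Product: 9 2-{(R)-[3,4-bis(benzyloxy)phenyl]({3-[4-(benzyloxy)-3-methoxyphenyl]prop-2-yn-1-yl}oxy)methyl}oxirane, both epimers at the oxirane CH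
Conditions: PdCl2(MeCN)2 (cat.), XPhos (cat.), Cs2CO3, MeCN, 70 °C
Reagents that add atoms: none
Why: Copper-free Sonogashira coupling of an electron-rich aryl bromide with the terminal alkyne; a carbonate base in place of an amine avoids ammonium halide, which could open the epoxide, and no stereocentre is touched.

Step 6
Reactants: 9 the epoxy aryl-alkyne ether (both epimers)
Product: 10 [(2S,3R,4E)-4-{[4-(benzyloxy)-3-methoxyphenyl]methylidene}-2-[3,4-bis(benzyloxy)phenyl]oxolan-3-yl]methanol
Conditions: Cp2TiCl2 (20 mol %), Mn dust, 2,4,6-collidine·HCl, THF (high dilution), rt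
Reagents that add atoms: none
Why: Mn reduces Cp2TiCl2 to Cp2TiCl, which binds the oxirane oxygen and cleaves the C8′–O bond by single-electron transfer, so a normally electrophilic epoxide carbon becomes the nucleophilic secondary β-titanoxy radical (titanocene(III) reductive epoxide opening with radical cyclisation, Nugent–RajanBabu chemistry in its collidinium-buffered catalytic form, a known reaction type for epoxy alkynes). Because this radical is planar, both oxirane epimers of 9 give the same intermediate and the step is stereoconvergent. The oxolane ring closes in the 5-exo-dig mode by attack on the proximal alkyne carbon C8, favoured over 6-endo-dig by orbital overlap and because only the exo mode gives an aryl-conjugated vinyl radical at C7. The new stereocentre C3 is controlled by the resident C2 centre: in the envelope-like transition state the C2 aryl group sits pseudo-equatorial and the CH2O[Ti] arm turns away from it, which should give the 2,3-trans ring. The linear α-aryl vinyl radical is then quenched in the alkene plane (capture by a second Ti(III) and protonolysis by collidinium with retention, or H abstraction from THF) from the open C5H2 flank rather than the flank walled by C3 and its titanoxymethyl arm, so hydrogen ends syn to C5 and the aryl group syn to C3, the E alkene that step 7 needs. The step needs cyclisation to outrun reduction or deoxygenation of the first radical, which the low stationary Ti(III) concentration, the dilution and the fast closure onto an aryl alkyne should secure, while benzyl ethers, arenes and the benzylic ether are inert to Ti(III).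

Step 7
Reactants: 10 the E-benzylidene oxolane alcohol
Product: 12 (R)-[4-(benzyloxy)-3-methoxyphenyl]{(3R,4R,5S)-5-[3,4-bis(benzyloxy)phenyl]-4-(hydroxymethyl)oxolan-3-yl}methanol, via benzylic organoborane 11 (not isolated)
Conditions: BH3·SMe2 (3 equiv), THF, 0 °C → rt; then aq NaOH, H2O2, 0 °C
Reagents that add atoms: hydrogen peroxide, OO; borane–dimethyl sulfide, C[S+](C)[BH3-] (boron, in 11 only)
Why: In this Brown hydroboration–oxidation boron goes to the less substituted alkene carbon C7 and hydrogen to ring carbon C4 in a concerted syn addition on the face opposite the C3 CH2O–boryl arm, which allylic 1,3-strain with the syn aryl group pushes into a pseudo-axial, face-blocking position, so the E geometry should translate into the 7R carbinol and the 3,4-cis ring (C4 R) at once, the C–B bond being oxidised with retention.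

Step 8
Reactants: 12 the tri-O-benzyl ether of the target
Product: 13 the target
Conditions: H2 (1 atm), 10% Pd/C, EtOAc–EtOH, rt, acid-free, stopped when uptake ends
Reagents that add atoms: none
Why: Catalytic hydrogenolysis cleaves the three aryl benzyl ethers faster than the hindered secondary benzylic C–O bonds under neutral conditions, and no stereocentre is involved.

Compound list
1 | 3,4-bis(benzyloxy)benzaldehyde | O=Cc1ccc(OCc2ccccc2)c(OCc2ccccc2)c1 | starting material
2 | vinylmagnesium bromide | C=C[Mg]Br | starting material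
3 | (±)-1-[3,4-bis(benzyloxy)phenyl]prop-2-en-1-ol | C=CC(O)c1ccc(OCc2ccccc2)c(OCc2ccccc2)c1 | intermediate
4 | (1S)-1-[3,4-bis(benzyloxy)phenyl]prop-2-en-1-ol | C=C[C@H](O)c1ccc(OCc2ccccc2)c(OCc2ccccc2)c1 | intermediate
5 | propargyl bromide (3-bromoprop-1-yne) | C#CCBr | starting material
6 | 1,2-bis(benzyloxy)-4-[(1S)-1-(prop-2-yn-1-yloxy)prop-2-en-1-yl]benzene | C=C[C@H](OCC#C)c1ccc(OCc2ccccc2)c(OCc2ccccc2)c1 | intermediate
7 | 2-{(R)-[3,4-bis(benzyloxy)phenyl](prop-2-yn-1-yloxy)methyl}oxirane, both epimers at the oxirane CH | C1OC1[C@H](OCC#C)c2ccc(OCc3ccccc3)c(OCc3ccccc3)c2 | intermediate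
8 | 1-(benzyloxy)-4-bromo-2-methoxybenzene | COc1cc(Br)ccc1OCc1ccccc1 | starting material
9 | 2-{(R)-[3,4-bis(benzyloxy)phenyl]({3-[4-(benzyloxy)-3-methoxyphenyl]prop-2-yn-1-yl}oxy)methyl}oxirane, both epimers at the oxirane CH | C1OC1[C@H](OCC#Cc2ccc(OCc3ccccc3)c(OC)c2)c2ccc(OCc3ccccc3)c(OCc3ccccc3)c2 | intermediate
10 | [(2S,3R,4E)-4-{[4-(benzyloxy)-3-methoxyphenyl]methylidene}-2-[3,4-bis(benzyloxy)phenyl]oxolan-3-yl]methanol | COc1cc(/C=C2/CO[C@H](c3ccc(OCc4ccccc4)c(OCc4ccccc4)c3)[C@H]2CO)ccc1OCc1ccccc1 | intermediate
11 | benzylic organoborane (C7–BH2, C9′–O–BH2; configuration as in 12) | COc1cc([C@H](B)[C@H]2CO[C@H](c3ccc(OCc4ccccc4)c(OCc4ccccc4)c3)[C@H]2COB)ccc1OCc1ccccc1 | intermediate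
12 | (R)-[4-(benzyloxy)-3-methoxyphenyl]{(3R,4R,5S)-5-[3,4-bis(benzyloxy)phenyl]-4-(hydroxymethyl)oxolan-3-yl}methanol | COc1cc([C@H](O)[C@H]2CO[C@H](c3ccc(OCc4ccccc4)c(OCc4ccccc4)c3)[C@H]2CO)ccc1OCc1ccccc1 | intermediate
13 | 4-[(2S,3R,4R)-4-[(R)-hydroxy(4-hydroxy-3-methoxyphenyl)methyl]-3-(hydroxymethyl)oxolan-2-yl]benzene-1,2-diol | COc1cc([C@H](O)[C@H]2CO[C@H](c3ccc(O)c(O)c3)[C@H]2CO)ccc1O | target

Total step count: 8
Longest linear sequence: 8 steps (1 → 13)

Steps most likely to fail

Step 6. The vinyl radical may be quenched from both flanks, which would scramble the alkene geometry and with it C7.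
- The fallback sets out from 7 and comes back at 12.
- The guaiacyl ring is kept out of the radical step, so no alkene geometry has to be controlled, and C7 is made by carbonyl addition instead.
- Ti(III) cyclisation of 7 onto the terminal alkyne should give the 4-methylidene oxolane alcohol F1.
- TBDPSCl/imidazole gives its silyl ether F2.
- 9-BBN then NaBO3 should add opposite to the silyloxymethyl arm and give the 3,4-cis primary alcohol F3.
- Buffered Dess–Martin oxidation gives the aldehyde F4.
- The aryl Grignard reagent F5, made from 8 and Mg, is added at −78 °C. The Felkin–Anh model (C3 branch as large group) and the chelate through the ring oxygen both point to the 7R carbinol silyl ether F6.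
- TBAF then gives 12.

Step 7. Borane may attack from both alkene faces (for instance by delivery from a transient O–B tether), or place boron at C4.
- The fallback sets out from 10 and comes back at 12.
- The source of stereocontrol is changed from the substrate alone to matched reagent plus substrate.
- The C9′ hydroxyl is capped with TBDPSCl/imidazole to give the silyl ether of 10 F7. This removes any tether and enlarges the wall on the blocked face.
- Hydroboration is run with enantiopure monoisopinocampheylborane from (+)-α-pinene. By analogy with simple trisubstituted alkenes this reagent is predicted to place boron on the C7 face that leads to 7R.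
- Oxidation with NaBO3 gives the 7R carbinol silyl ether F6, and TBAF returns 12.

Step 8. Hydrogenolytic loss of the benzylic C7 hydroxyl, or opening of the C2–O1 bond, may accompany debenzylation.
- The fallback sets out from 12 and ends at 13.
- The reductive step is moved to a substrate whose carbinol oxygen is shielded, and the synthesis ends with a non-reductive unmasking.
- TBSCl/imidazole/DMAP converts 12 into the 7,9′-bis-TBS ether F8.
- H2, Pd/C removes the three aryl benzyl groups to give the triphenol bis-TBS ether F9.
- Acetic-acid-buffered TBAF (or Et3N·3HF) under argon gives 13.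

Further compounds
F1 | step 6 | [(2S,3R)-2-[3,4-bis(benzyloxy)phenyl]-4-methylideneoxolan-3-yl]methanol | C=C1CO[C@H](c2ccc(OCc3ccccc3)c(OCc3ccccc3)c2)[C@H]1CO
F2 | step 6 | tert-butyldiphenylsilyl ether of F1 | C=C1CO[C@H](c2ccc(OCc3ccccc3)c(OCc3ccccc3)c2)[C@H]1CO[Si](c2ccccc2)(c2ccccc2)C(C)(C)C
F3 | step 6 | 2,3-trans-3,4-cis [5-[3,4-bis(benzyloxy)phenyl]-4-(TBDPS-oxymethyl)oxolan-3-yl]methanol (ring centres as in 12) | OC[C@H]1CO[C@H](c2ccc(OCc3ccccc3)c(OCc3ccccc3)c2)[C@H]1CO[Si](c2ccccc2)(c2ccccc2)C(C)(C)C
F4 | step 6 | corresponding oxolane-3-carbaldehyde (ring centres as in 12) | O=C[C@H]1CO[C@H](c2ccc(OCc3ccccc3)c(OCc3ccccc3)c2)[C@H]1CO[Si](c2ccccc2)(c2ccccc2)C(C)(C)C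
F5 | step 6 | [4-(benzyloxy)-3-methoxyphenyl]magnesium bromide | COc1cc([Mg]Br)ccc1OCc1ccccc1
F6 | step 6 | C9′-O-TBDPS ether of 12 (7R) | COc1cc([C@H](O)[C@H]2CO[C@H](c3ccc(OCc4ccccc4)c(OCc4ccccc4)c3)[C@H]2CO[Si](c3ccccc3)(c3ccccc3)C(C)(C)C)ccc1OCc1ccccc1
F7 | step 7 | C9′-O-TBDPS ether of 10 (2S,3R,4E) | COc1cc(/C=C2/CO[C@H](c3ccc(OCc4ccccc4)c(OCc4ccccc4)c3)[C@H]2CO[Si](c3ccccc3)(c3ccccc3)C(C)(C)C)ccc1OCc1ccccc1
F8 | step 8 | 7,9′-bis-O-TBS ether of 12 | COc1cc([C@H](O[Si](C)(C)C(C)(C)C)[C@H]2CO[C@H](c3ccc(OCc4ccccc4)c(OCc4ccccc4)c3)[C@H]2CO[Si](C)(C)C(C)(C)C)ccc1OCc1ccccc1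
F9 | step 8 | 7,9′-bis-O-TBS ether of 13 | COc1cc([C@H](O[Si](C)(C)C(C)(C)C)[C@H]2CO[C@H](c3ccc(O)c(O)c3)[C@H]2CO[Si](C)(C)C(C)(C)C)ccc1O
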